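**Retrosynthetic overview**
1. Target ⇐ C7 acetylation ⇐ 1,2-dioxane closed last and transannularly (C8–OOH onto a C11 allyl cation) ⇐ perhydrolysis of a (7S,8R) cis-epoxide with inversion at C8.
2. The 14-membered carbocycle and the cis-γ-lactone form together: C1–C2 bond from a carbene-generated homoenolate (C1, the β-carbon of an enal) adding to the C2 aldehyde of an acyclic bis-enal; α-methylenation follows.
3. Bis-enal ⇐ C11–C12 Nozaki–Hiyama–Kishi coupling (Z-alkenyl iodide), C4–C5 B-alkyl Suzuki coupling (E-enol triflate), C1=C15 cross-metathesis.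
4. Building blocks: nerol (Sharpless epoxidation sets C7/C8), but-2-yn-1-ol (Z-alkenyl iodide), ethyl acetoacetate (E-enol triflate).
5. Ring order: oxirane → macrocarbocycle + γ-lactone (one step) → 1,2-dioxane.

Convention and assumption: macrocycles are named with cembrane numbering (ring C1–C14; C15 = lactone α-carbon on C1, C16 = carbonyl, lactone O on C2, C17 = exocyclic CH2; C18, C19, C20 = methyls on C4, C8, C12), in which the target is (1S,2S,3E,7S,8S,11R,12Z). C11 is carried as a 1:1 epimer mixture (no descriptor in its SMILES) from step 10 until step 18 makes it a single centre.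

**Route**

Step 1
Reactants: 1 ethyl acetoacetate
Product: 2 ethyl (2E)-3-{[(trifluoromethyl)sulfonyl]oxy}but-2-enoate
Conditions: (CF3SO2)2O, Me4NOH (aq.), toluene, 5 → 20 °C
Reagents that add atoms: trifluoromethanesulfonic anhydride, O=S(=O)(OS(=O)(=O)C(F)(F)F)C(F)(F)F
Why: Stereoselective enol triflation under Schotten–Baumann conditions; the non-chelating tetramethylammonium enolate gives the (E)-enol triflate.

Step 2
Reactants: 3 but-2-yn-1-ol
Product: 5 (2Z)-3-iodobut-2-en-1-ol, via cyclic vinylalanate 4 (not isolated)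
Conditions: NaAlH2(OCH2CH2OCH3)2, THF, 0 → 20 °C; then I2, −78 °C
Reagents that add atoms: iodine, II
Why: Hydroxyl-directed trans-hydroalumination puts aluminium on C3 anti to the new C2–H, and iodinolysis with retention gives the Z-iodide.

Step 3
Reactants: 5 (2Z)-3-iodobut-2-en-1-ol
Product: 6 (2Z)-1-bromo-3-iodobut-2-ene
Conditions: PBr3 (0.4 equiv), Et2O, 0 °C
Reagents that add atoms: phosphorus tribromide, BrP(Br)Br
Why: SN2 bromination of a primary allylic alcohol through its phosphite ester, without allylic transposition or loss of alkene geometry.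

Step 4
Reactants: 6 (2Z)-1-bromo-3-iodobut-2-ene
Product: 7 (2Z)-2-iodohexa-2,5-diene
Conditions: CH2=CHMgBr, CuI (10 mol%), THF, −30 → 0 °C
Reagents that add atoms: vinylmagnesium bromide, C=C[Mg]Br
Why: Copper-catalysed SN2 allylic substitution of the primary bromide by the vinyl organomagnesium reagent; the alkenyl iodide is inert at this temperature.

Step 5
Reactants: 8 nerol
Product: 9 [(2S,3R)-3-methyl-3-(4-methylpent-3-en-1-yl)oxiran-2-yl]methanol
Conditions: Ti(O-i-Pr)4 (5 mol%), L-(+)-diisopropyl tartrate (6 mol%), t-BuOOH, 4 Å MS, CH2Cl2, −20 °C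
Reagents that add atoms: tert-butyl hydroperoxide, CC(C)(C)OO
Why: Sharpless asymmetric epoxidation of the Z-allylic alcohol; L-(+)-tartrate gives the (2S,3R) cis-epoxide, which fixes C7 and (after inversion in step 17) C8.

Step 6
Reactants: 9 [(2S,3R)-3-methyl-3-(4-methylpent-3-en-1-yl)oxiran-2-yl]methanol
Product: 10 (2R,3R)-3-methyl-3-(4-methylpent-3-en-1-yl)oxirane-2-carbaldehyde
Conditions: Dess–Martin periodinane, NaHCO3, CH2Cl2, 0 → 20 °C
Reagents that add atoms: none
Why: Buffered Dess–Martin oxidation gives the α,β-epoxy aldehyde without epimerisation or ring opening.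

Step 7
Reactants: 10 (2R,3R)-3-methyl-3-(4-methylpent-3-en-1-yl)oxirane-2-carbaldehyde
Product: 11 (2S,3R)-2-ethenyl-3-methyl-3-(4-methylpent-3-en-1-yl)oxirane
Conditions: Ph3PCH3Br, KN(SiMe3)2, THF, −78 → 0 °C
Reagents that add atoms: methyltriphenylphosphonium bromide, C[P+](c1ccccc1)(c1ccccc1)c1ccccc1.[Br-]
Why: Wittig methylenation with the non-stabilised ylide leaves both oxirane stereocentres untouched.

Step 8
Reactants: 11 (2S,3R)-2-ethenyl-3-methyl-3-(4-methylpent-3-en-1-yl)oxirane; 2 ethyl (2E)-3-{[(trifluoromethyl)sulfonyl]oxy}but-2-enoate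
Product: 13 ethyl (2E)-3-methyl-5-[(2S,3R)-3-methyl-3-(4-methylpent-3-en-1-yl)oxiran-2-yl]pent-2-enoate, via B-alkyl-9-BBN adduct 12 (not isolated)
Conditions: 9-BBN dimer, THF, 0 → 20 °C; then 2, PdCl2(dppf) (5 mol%), AsPh3 (10 mol%), Cs2CO3, DMF/H2O, 20 °C
Reagents that add atoms: none
Why: Anti-Markovnikov hydroboration of the only monosubstituted alkene, then B-alkyl Suzuki–Miyaura coupling with retention at the enol triflate, fixes the 3E trisubstituted alkene.

Step 9
Reactants: 13 ethyl (2E)-3-methyl-5-[(2S,3R)-3-methyl-3-(4-methylpent-3-en-1-yl)oxiran-2-yl]pent-2-enoate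
Product: 14 ethyl (2E)-3-methyl-5-[(2S,3R)-3-methyl-3-(3-oxopropyl)oxiran-2-yl]pent-2-enoate
Conditions: O3, pyridine (3 equiv), CH2Cl2, −78 °C
Reagents that add atoms: ozone, [O-][O+]=O
Why: Ozonolysis takes the electron-rich trisubstituted alkene in preference to the conjugated ester alkene, and pyridine decomposes the carbonyl oxide directly to the aldehyde.

Step 10
Reactants: 14 ethyl (2E)-3-methyl-5-[(2S,3R)-3-methyl-3-(3-oxopropyl)oxiran-2-yl]pent-2-enoate; 7 (2Z)-2-iodohexa-2,5-diene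
Product: 15 ethyl (2E)-5-{(2S,3R)-3-[(4Z)-3-hydroxy-4-methylocta-4,7-dien-1-yl]-3-methyloxiran-2-yl}-3-methylpent-2-enoate (1:1 carbinol epimers)
Conditions: CrCl2 (4 equiv), NiCl2 (1 mol%), DMSO, 20 °C
Reagents that add atoms: none
Why: Nozaki–Hiyama–Kishi coupling: the alkenylchromium species keeps the Z geometry and adds only to the aldehyde (ester and oxirane inert); the new C11 carbinol forms unselectively and is made uniform in step 18.

Step 11
Reactants: 15 ethyl (2E)-5-{(2S,3R)-3-[(4Z)-3-hydroxy-4-methylocta-4,7-dien-1-yl]-3-methyloxiran-2-yl}-3-methylpent-2-enoate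
Product: 16 (2E)-5-{(2S,3R)-3-[(4Z)-3-hydroxy-4-methylocta-4,7-dien-1-yl]-3-methyloxiran-2-yl}-3-methylpent-2-en-1-ol
Conditions: (i-Bu)2AlH (3.3 equiv), CH2Cl2, −78 °C; aq. potassium sodium tartrate work-up
Reagents that add atoms: none
Why: 1,2-Reduction of the enoate by diisobutylaluminium hydride at low temperature, with neutral work-up to protect the epoxy alcohol.

Step 12
Reactants: 16 (2E)-5-{(2S,3R)-3-[(4Z)-3-hydroxy-4-methylocta-4,7-dien-1-yl]-3-methyloxiran-2-yl}-3-methylpent-2-en-1-ol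
Product: 17 (2E)-5-{(2S,3R)-3-[(4Z)-3-hydroxy-4-methylocta-4,7-dien-1-yl]-3-methyloxiran-2-yl}-3-methylpent-2-enal
Conditions: TEMPO (10 mol%), PhI(OAc)2 (1.1 equiv), NaHCO3, CH2Cl2, 0 → 20 °C
Reagents that add atoms: none
Why: Oxoammonium (TEMPO) oxidation takes the primary allylic alcohol and leaves the hindered secondary one; the buffer prevents acid-induced opening of the oxirane by the C11 hydroxyl.

Step 13
Reactants: 17 (2E)-5-{(2S,3R)-3-[(4Z)-3-hydroxy-4-methylocta-4,7-dien-1-yl]-3-methyloxiran-2-yl}-3-methylpent-2-enal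
Product: 18 (4Z)-4-methyl-1-{(2R,3S)-2-methyl-3-[(3E)-3-methyl-5-oxopent-3-en-1-yl]oxiran-2-yl}octa-4,7-dien-3-yl 2,2-dimethylpropanoate
Conditions: t-BuCOCl, DMAP (20 mol%), pyridine, CH2Cl2, 0 → 20 °C
Reagents that add atoms: pivaloyl chloride, CC(C)(C)C(=O)Cl
Why: DMAP-catalysed acylation; the pivalate has no α-hydrogen, so it masks C11–OH through the basic steps and later serves as the leaving group.

Step 14
Reactants: 18 (4Z)-4-methyl-1-{(2R,3S)-2-methyl-3-[(3E)-3-methyl-5-oxopent-3-en-1-yl]oxiran-2-yl}octa-4,7-dien-3-yl 2,2-dimethylpropanoate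
Product: 19 (4Z,7E)-4-methyl-1-{(2R,3S)-2-methyl-3-[(3E)-3-methyl-5-oxopent-3-en-1-yl]oxiran-2-yl}-9-oxonona-4,7-dien-3-yl 2,2-dimethylpropanoate
Conditions: crotonaldehyde (5 equiv), second-generation Hoveyda–Grubbs catalyst RuCl2(H2IMes)(=CH-C6H4-2-O-i-Pr) (5 mol%), 1,4-benzoquinone (10 mol%), CH2Cl2, 40 °C
Reagents that add atoms: (E)-but-2-enal, C/C=C/C=O
Why: Olefin cross-metathesis of the monosubstituted alkene (the trisubstituted alkenes and the existing enal do not take part) gives the E-enal.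

Step 15
Reactants: 19 (4Z,7E)-4-methyl-1-{(2R,3S)-2-methyl-3-[(3E)-3-methyl-5-oxopent-3-en-1-yl]oxiran-2-yl}-9-oxonona-4,7-dien-3-yl 2,2-dimethylpropanoate
Product: 20 (1S,2R,3E,7S,8R,12Z)-7,8-epoxy-11-(pivaloyloxy)cembra-3,12-dien-16,2-olide
Conditions: cis-2-mesityl-5a,10b-dihydro-4H,6H-indeno[2,1-b][1,2,4]triazolo[4,3-d][1,4]oxazin-2-ium chloride (20 mol%; enantiomer as required for the 1S,2R lactone), DBU (20 mol%), THF, 2 mM (syringe pump, 12 h), 40 °C
Reagents that add atoms: none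
Why: Proposed new method: the triazolylidene adds to the less hindered C16 enal, the resulting Breslow intermediate reacts as a homoenolate whose C1 attacks the tethered C2 aldehyde (1,2-addition to the β,β-disubstituted enal, itself a poor homoenolate donor), and the alkoxide then acylates intramolecularly and releases the carbene; the closest known reaction is the intermolecular, cis-selective carbene-catalysed enal + aldehyde γ-butyrolactone annulation, run here intramolecularly at high dilution so that the 14-membered ring, the lactone and both new stereocentres arise at once (cis C1/C2 from the usual annulation preference, absolute sense from the chiral triazolium).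

Step 16
Reactants: 20 (1S,2R,3E,7S,8R,12Z)-7,8-epoxy-11-(pivaloyloxy)cembra-3,12-dien-16,2-olide
Product: 23 (1S,2S,3E,7S,8R,12Z)-7,8-epoxy-11-(pivaloyloxy)cembra-3,12,15(17)-trien-16,2-olide, via Mannich base 21 (not isolated), via methiodide 22 (not isolated)
Conditions: LiN(i-Pr)2, THF, −78 °C; CH2=NMe2+ I−, −78 → 0 °C; then MeI, THF/MeOH, 20 °C; then NaHCO3 (aq.), EtOAc, 20 °C
Reagents that add atoms: N,N-dimethylmethyleneiminium iodide (Eschenmoser's salt), C=[N+](C)C.[I-]
Why: α-Methylenation by Mannich reaction of the lactone lithium enolate, N-methylation and E1cB elimination of trimethylamine; C1 and C2 are not touched.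

Step 17
Reactants: 23 (1S,2S,3E,7S,8R,12Z)-7,8-epoxy-11-(pivaloyloxy)cembra-3,12,15(17)-trien-16,2-olide
Product: 24 (1S,2S,3E,7S,8S,12Z)-8-hydroperoxy-7-hydroxy-11-(pivaloyloxy)cembra-3,12,15(17)-trien-16,2-olide
Conditions: H2O2 (anhydrous, in Et2O, 10 equiv), H3PMo12O40 (3 mol%), Et2O, 20 °C
Reagents that add atoms: hydrogen peroxide, OO
Why: Phosphomolybdic-acid-catalysed perhydrolysis of the trisubstituted epoxide: H2O2 attacks the tertiary C8 with inversion while the C7–O bond is kept, giving the (7S,8S) hydroxy hydroperoxide.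

Step 18
Reactants: 24 (1S,2S,3E,7S,8S,12Z)-8-hydroperoxy-7-hydroxy-11-(pivaloyloxy)cembra-3,12,15(17)-trien-16,2-olide
Product: 25 (1S,2S,3E,7S,8S,11R,12Z)-8,11-epidioxy-7-hydroxycembra-3,12,15(17)-trien-16,2-olide
Conditions: BF3·OEt2 (1.2 equiv), 4 Å MS, CH2Cl2 (1 mM), −60 → −20 °C
Reagents that add atoms: none
Why: Lewis-acid ionisation of the allylic pivalate gives an allyl cation that the terminal oxygen of the C8 hydroperoxide captures at C11 (SN1 O-alkylation, 6-exo cycloperoxidation); both C11 epimers converge because only the cis-bridged (11R) dioxane can span the macrocycle, and the 12Z geometry is kept because capture is faster than rotation.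

Step 19
Reactants: 25 (1S,2S,3E,7S,8S,11R,12Z)-8,11-epidioxy-7-hydroxycembra-3,12,15(17)-trien-16,2-olide
Product: 26 (1S,2S,3E,7S,8S,11R,12Z)-7-acetoxy-8,11-epidioxycembra-3,12,15(17)-trien-16,2-olide (target)
Conditions: Ac2O, DMAP (10 mol%), pyridine, CH2Cl2, 0 °C
Reagents that add atoms: acetic anhydride, CC(=O)OC(C)=O
Why: DMAP-catalysed acetylation of the secondary C7 alcohol under conditions mild enough for the 1,2-dioxane and the α-methylene lactone.

**Compound list**
1 | ethyl acetoacetate | CCOC(=O)CC(C)=O | starting material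
2 | ethyl (2E)-3-{[(trifluoromethyl)sulfonyl]oxy}but-2-enoate | CCOC(=O)/C=C(\C)OS(=O)(=O)C(F)(F)F | intermediate
3 | but-2-yn-1-ol | CC#CCO | starting material
4 | sodium 2,2-bis(2-methoxyethoxy)-3-methyl-2,5-dihydro-1,2-oxaaluminol-2-uide (cyclic vinylalanate, not isolated) | [Na+].CC1=CCO[Al-]1(OCCOC)OCCOC | intermediate
5 | (2Z)-3-iodobut-2-en-1-ol | C/C(I)=C/CO | intermediate
6 | (2Z)-1-bromo-3-iodobut-2-ene | C/C(I)=C/CBr | intermediate
7 | (2Z)-2-iodohexa-2,5-diene | C/C(I)=C/CC=C | intermediate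
8 | nerol, (2Z)-3,7-dimethylocta-2,6-dien-1-ol | CC(C)=CCC/C(C)=C\CO | starting material
9 | [(2S,3R)-3-methyl-3-(4-methylpent-3-en-1-yl)oxiran-2-yl]methanol | OC[C@@H]1O[C@]1(C)CCC=C(C)C | intermediate
10 | (2R,3R)-3-methyl-3-(4-methylpent-3-en-1-yl)oxirane-2-carbaldehyde | O=C[C@@H]1O[C@]1(C)CCC=C(C)C | intermediate
11 | (2S,3R)-2-ethenyl-3-methyl-3-(4-methylpent-3-en-1-yl)oxirane | C=C[C@@H]1O[C@]1(C)CCC=C(C)C | intermediate
12 | 9-{2-[(2S,3R)-3-methyl-3-(4-methylpent-3-en-1-yl)oxiran-2-yl]ethyl}-9-borabicyclo[3.3.1]nonane (not isolated) | C(C[C@@H]1O[C@]1(C)CCC=C(C)C)B2C3CCCC2CCC3 | intermediate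
13 | ethyl (2E)-3-methyl-5-[(2S,3R)-3-methyl-3-(4-methylpent-3-en-1-yl)oxiran-2-yl]pent-2-enoate | CCOC(=O)/C=C(\C)CC[C@@H]1O[C@]1(C)CCC=C(C)C | intermediate
14 | ethyl (2E)-3-methyl-5-[(2S,3R)-3-methyl-3-(3-oxopropyl)oxiran-2-yl]pent-2-enoate | CCOC(=O)/C=C(\C)CC[C@@H]1O[C@]1(C)CCC=O | intermediate
15 | ethyl (2E)-5-{(2S,3R)-3-[(4Z)-3-hydroxy-4-methylocta-4,7-dien-1-yl]-3-methyloxiran-2-yl}-3-methylpent-2-enoate (1:1 carbinol epimers) | CCOC(=O)/C=C(\C)CC[C@@H]1O[C@]1(C)CCC(O)/C(C)=C\CC=C | intermediate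
16 | (2E)-5-{(2S,3R)-3-[(4Z)-3-hydroxy-4-methylocta-4,7-dien-1-yl]-3-methyloxiran-2-yl}-3-methylpent-2-en-1-ol | OC/C=C(\C)CC[C@@H]1O[C@]1(C)CCC(O)/C(C)=C\CC=C | intermediate
17 | (2E)-5-{(2S,3R)-3-[(4Z)-3-hydroxy-4-methylocta-4,7-dien-1-yl]-3-methyloxiran-2-yl}-3-methylpent-2-enal | O=C/C=C(\C)CC[C@@H]1O[C@]1(C)CCC(O)/C(C)=C\CC=C | intermediate
18 | (4Z)-4-methyl-1-{(2R,3S)-2-methyl-3-[(3E)-3-methyl-5-oxopent-3-en-1-yl]oxiran-2-yl}octa-4,7-dien-3-yl 2,2-dimethylpropanoate | O=C/C=C(\C)CC[C@@H]1O[C@]1(C)CCC(OC(=O)C(C)(C)C)/C(C)=C\CC=C | intermediate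
19 | (4Z,7E)-4-methyl-1-{(2R,3S)-2-methyl-3-[(3E)-3-methyl-5-oxopent-3-en-1-yl]oxiran-2-yl}-9-oxonona-4,7-dien-3-yl 2,2-dimethylpropanoate | O=C/C=C(\C)CC[C@@H]1O[C@]1(C)CCC(OC(=O)C(C)(C)C)/C(C)=C\C/C=C/C=O | intermediate
20 | (1S,2R,3E,7S,8R,12Z)-7,8-epoxy-11-(pivaloyloxy)cembra-3,12-dien-16,2-olide (cis-fused lactone) | C1C(=O)O[C@H]2/C=C(\C)CC[C@@H]3O[C@]3(C)CCC(OC(=O)C(C)(C)C)/C(C)=C\C[C@@H]12 | intermediate
21 | (1S,2R,3E,7S,8R,12Z)-17-(dimethylamino)-7,8-epoxy-11-(pivaloyloxy)cembra-3,12-dien-16,2-olide (C15 epimers, not isolated) | CN(C)CC1C(=O)O[C@H]2/C=C(\C)CC[C@@H]3O[C@]3(C)CCC(OC(=O)C(C)(C)C)/C(C)=C\C[C@@H]12 | intermediate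
22 | N-methyl ammonium iodide of 21, 17-(trimethylammonio) lactone iodide (not isolated) | C[N+](C)(C)CC1C(=O)O[C@H]2/C=C(\C)CC[C@@H]3O[C@]3(C)CCC(OC(=O)C(C)(C)C)/C(C)=C\C[C@@H]12.[I-] | intermediate
23 | (1S,2S,3E,7S,8R,12Z)-7,8-epoxy-11-(pivaloyloxy)cembra-3,12,15(17)-trien-16,2-olide | C=C1C(=O)O[C@H]2/C=C(\C)CC[C@@H]3O[C@]3(C)CCC(OC(=O)C(C)(C)C)/C(C)=C\C[C@@H]12 | intermediate
24 | (1S,2S,3E,7S,8S,12Z)-8-hydroperoxy-7-hydroxy-11-(pivaloyloxy)cembra-3,12,15(17)-trien-16,2-olide | C=C1C(=O)O[C@H]2/C=C(\C)CC[C@H](O)[C@](OO)(C)CCC(OC(=O)C(C)(C)C)/C(C)=C\C[C@@H]12 | intermediate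
25 | (1S,2S,3E,7S,8S,11R,12Z)-8,11-epidioxy-7-hydroxycembra-3,12,15(17)-trien-16,2-olide | C=C1C(=O)O[C@H]2/C=C(\C)CC[C@H](O)[C@]3(C)CC[C@@H](OO3)/C(C)=C\C[C@@H]12 | intermediate
26 | (1S,2S,3E,7S,8S,11R,12Z)-7-acetoxy-8,11-epidioxycembra-3,12,15(17)-trien-16,2-olide | C=C1C(=O)O[C@H]2/C=C(\C)CC[C@H](OC(C)=O)[C@]3(C)CC[C@@H](OO3)/C(C)=C\C[C@@H]12 | target

**Totals and risks**

Total step count: 19. Longest linear sequence: 15 steps (nerol 8 → 26, steps 5–19).

Steps most likely to fail: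

Step 15 (carbene-catalysed macro-annulation). The risks are oligomerisation, base-induced conjugation of the skipped dienal, and the facial selectivity of the catalyst (its sense is not assigned in advance). Fallback, a ketyl–olefin reductive lactonisation in place of carbene catalysis: it sets out from 18. Cross-metathesis with methyl acrylate (same ruthenium catalyst) gives methyl (2E,5Z)-6-methyl-9-{(2R,3S)-2-methyl-3-[(3E)-3-methyl-5-oxopent-3-en-1-yl]oxiran-2-yl}-7-(pivaloyloxy)nona-2,5-dienoate F1. SmI2 (2.5 equiv) with t-BuOH in THF at −78 °C under high dilution then generates the C2 ketyl, which adds to C1 of the enoate and lactonises with loss of methanol. The cis isomer is separated and the route is rejoined at 20.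

Step 17 (perhydrolysis of the macrocyclic epoxide). The risks are loss of inversion at C8 and acid-induced rearrangement. Fallback, a bromohydrin followed by silver-assisted perhydrolysis: it sets out from 23. MgBr2·OEt2 in Et2O opens the epoxide at the tertiary carbon to give (1S,2S,3E,7S,8S,12Z)-8-bromo-7-hydroxy-11-(pivaloyloxy)cembra-3,12,15(17)-trien-16,2-olide F2. AgO2CCF3 with anhydrous H2O2 in Et2O then replaces bromide by OOH with anchimeric assistance from the C7 hydroxyl (net retention at C8), and the route is rejoined at 24.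

Step 18 (transannular cycloperoxidation). The risks are capture of the cation by the C7 hydroxyl instead of the hydroperoxide, and incomplete ionisation of the pivalate. Fallback, halide abstraction by silver from a silylated precursor in place of Lewis-acid ionisation of the ester: it sets out from 24. Me3SiBr (3 equiv) in CH2Cl2 at −20 °C converts the allylic pivalate into the allylic bromide and silylates both O–H groups, giving (1S,2S,3E,7S,8S,12Z)-11-bromo-7-(trimethylsilyloxy)-8-(trimethylsilylperoxy)cembra-3,12,15(17)-trien-16,2-olide F3. AgOSO2CF3 with 2,6-di-tert-butyl-4-methylpyridine then abstracts bromide, the silyl peroxide closes the dioxane, and aqueous work-up removes the C7 silyl group, rejoining the route at 25.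

Further compounds
F1 | step 15 | methyl (2E,5Z)-6-methyl-9-{(2R,3S)-2-methyl-3-[(3E)-3-methyl-5-oxopent-3-en-1-yl]oxiran-2-yl}-7-(pivaloyloxy)nona-2,5-dienoate | O=C/C=C(\C)CC[C@@H]1O[C@]1(C)CCC(OC(=O)C(C)(C)C)/C(C)=C\C/C=C/C(=O)OC
F2 | step 17 | (1S,2S,3E,7S,8S,12Z)-8-bromo-7-hydroxy-11-(pivaloyloxy)cembra-3,12,15(17)-trien-16,2-olide | C=C1C(=O)O[C@H]2/C=C(\C)CC[C@H](O)[C@](Br)(C)CCC(OC(=O)C(C)(C)C)/C(C)=C\C[C@@H]12
F3 | step 18 | (1S,2S,3E,7S,8S,12Z)-11-bromo-7-(trimethylsilyloxy)-8-(trimethylsilylperoxy)cembra-3,12,15(17)-trien-16,2-olide | C=C1C(=O)O[C@H]2/C=C(\C)CC[C@H](O[Si](C)(C)C)[C@](OO[Si](C)(C)C)(C)CCC(Br)/C(C)=C\C[C@@H]12
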